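**Strategy**

The isoflavan is cut across ring C at C4–C4a and O1–C2. C4a is an ortho carbon of the symmetric ring A phenol whose hydroxyl is O1 (both ortho carbons equivalent, para carbon blocked by prenyl), and C4–C3–C2 with ring B on C3 is a 2-arylacrolein. One amine-catalysed operation joins them: Friedel–Crafts addition of the phenol to the enal CH2 (C4–C4a), enantioselective protonation at C3, and lactol closure (O1–C2) that forms ring C. The precursors are 3,5-dimethoxy-4-prenylphenol and the 2-arylacrolein of the silyl-protected ring B chromene, which is annulated through the 2-hydroxyl of 2,4-dihydroxybenzaldehyde so that the pyran oxygen sits on C2′ and the free hydroxyl on C4′.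

Key step: step 10

Assumption: the (S)-tert-leucine-derived diamine salt is taken to protonate the enamine on the face that gives (3R); if a pilot run shows the opposite sense, its (R)-antipode (from D-tert-leucine) takes its place and nothing else changes.

**Route**

Step 1
Reactants: 1 3,5-dimethoxyphenol
Product: 2 (3,5-dimethoxyphenoxy)tri(propan-2-yl)silane
Conditions: iPr3SiCl, imidazole, DMF, rt
Reagents that add atoms: chlorotri(propan-2-yl)silane, CC(C)[Si](Cl)(C(C)C)C(C)C
Why: Imidazole-promoted O-silylation of the only hydroxyl gives a bulky, weakly coordinating aryl silyl ether, which the regioselective metalation of the next step requires.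

Step 2
Reactants: 2 (3,5-dimethoxyphenoxy)tri(propan-2-yl)silane; 3 prenyl bromide (1-bromo-3-methylbut-2-ene)
Product: 5 [3,5-dimethoxy-4-(3-methylbut-2-en-1-yl)phenoxy]tri(propan-2-yl)silane, via aryllithium 4 (not isolated)
Conditions: n-BuLi, THF, 0 °C → rt; then CuBr·SMe2 (10 mol %), 3, −78 °C → rt
Reagents that add atoms: none
Why: Directed ortho-metalation should place lithium on the carbon between the two cooperating methoxy groups (the positions next to the hindered silyloxy group are not metalated), and copper-catalysed allylic substitution at the primary carbon of prenyl bromide should give the linear prenyl arene.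

Step 3
Reactants: 5 [3,5-dimethoxy-4-(3-methylbut-2-en-1-yl)phenoxy]tri(propan-2-yl)silane
Product: 6 3,5-dimethoxy-4-(3-methylbut-2-en-1-yl)phenol
Conditions: Bu4NF, AcOH (1:1), THF, 0 °C
Reagents that add atoms: none
Why: Fluoride-mediated desilylation of the aryl silyl ether, buffered with acetic acid so that the electron-rich phenol is never handled as its air-sensitive phenoxide.

Step 4
Reactants: 7 2,4-dihydroxybenzaldehyde
Product: 8 2-hydroxy-4-{[tri(propan-2-yl)silyl]oxy}benzaldehyde
Conditions: iPr3SiCl (1.05 equiv), imidazole, CH2Cl2, 0 °C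
Reagents that add atoms: chlorotri(propan-2-yl)silane, CC(C)[Si](Cl)(C(C)C)C(C)C
Why: Chemoselective O-silylation, because the 2-hydroxyl is tied up in the hydrogen bond to the formyl group and is ortho-flanked, so the 4-hydroxyl reacts first; this leaves the 2-hydroxyl free for the pyran annulation that ring B needs.

Step 5
Reactants: 8 2-hydroxy-4-{[tri(propan-2-yl)silyl]oxy}benzaldehyde; 9 2-methylbut-3-yn-2-ol
Product: 11 2-[(2-methylbut-3-yn-2-yl)oxy]-4-{[tri(propan-2-yl)silyl]oxy}benzaldehyde, via trifluoroacetate 10 (not isolated)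
Conditions: 9, (CF3CO)2O, DBU, MeCN, −5 °C; the solution of 10 then added to 8, DBU, CuCl2·2H2O (1 mol %), MeCN, −5 °C → rt
Reagents that add atoms: none
Why: Copper-catalysed propargylic etherification, in which the copper acetylide of ester 10 ionises to an allenylidene-type electrophile that the phenoxide traps at the tertiary carbon under conditions mild enough for the aldehyde and the silyl ether.

Step 6
Reactants: 11 2-[(2-methylbut-3-yn-2-yl)oxy]-4-{[tri(propan-2-yl)silyl]oxy}benzaldehyde
Product: 13 2,2-dimethyl-5-{[tri(propan-2-yl)silyl]oxy}-2H-chromene-8-carbaldehyde, via allenylphenol 12 (not isolated)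
Conditions: o-xylene, 140 °C
Reagents that add atoms: none
Why: Aromatic propargyl Claisen rearrangement can only go to C3 (the other ortho carbon carries the formyl group), and tautomerisation to 12, 1,5-hydrogen shift and oxa-6π electrocyclisation should give the chromene with the pyran oxygen next to the formyl-bearing carbon and the silyloxy group para to it.

Step 7
Reactants: 13 2,2-dimethyl-5-{[tri(propan-2-yl)silyl]oxy}-2H-chromene-8-carbaldehyde
Product: 14 {[8-(2-methoxyethenyl)-2,2-dimethyl-2H-chromen-5-yl]oxy}tri(propan-2-yl)silane (E/Z mixture)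
Conditions: Ph3P(CH2OMe)Cl, KN(SiMe3)2, THF, 0 °C; then 13, 0 °C → rt
Reagents that add atoms: (methoxymethyl)triphenylphosphonium chloride, COC[P+](c1ccccc1)(c1ccccc1)c1ccccc1.[Cl-]
Why: Wittig methoxymethylenation of the aryl aldehyde; the alkene geometry is of no consequence because both isomers hydrolyse to the same aldehyde.

Step 8
Reactants: 14 {[8-(2-methoxyethenyl)-2,2-dimethyl-2H-chromen-5-yl]oxy}tri(propan-2-yl)silane
Product: 15 (2,2-dimethyl-5-{[tri(propan-2-yl)silyl]oxy}-2H-chromen-8-yl)acetaldehyde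
Conditions: 1 M aq. HCl–THF (1:4), 40 °C; crude product used at once
Reagents that add atoms: water, O
Why: Acid-catalysed enol ether hydrolysis (C-protonation, hydration, loss of methanol) completes the one-carbon homologation, and aryl triisopropylsilyl ethers and 2,2-dimethylchromenes should tolerate dilute aqueous acid at this temperature.

Step 9
Reactants: 15 (2,2-dimethyl-5-{[tri(propan-2-yl)silyl]oxy}-2H-chromen-8-yl)acetaldehyde
Product: 16 2-(2,2-dimethyl-5-{[tri(propan-2-yl)silyl]oxy}-2H-chromen-8-yl)prop-2-enal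
Conditions: 37 % aq. HCHO, pyrrolidine (10 mol %), EtCO2H (10 mol %), iPrOH, 45 °C; kept cold in solution and used within hours
Reagents that add atoms: formaldehyde, C=O
Why: Amine-catalysed α-methylenation (Mannich condensation with formaldehyde followed by β-elimination of the amine) of the enolisable arylacetaldehyde should give the 2-arylacrolein.

Step 10
Reactants: 6 3,5-dimethoxy-4-(3-methylbut-2-en-1-yl)phenol; 16 2-(2,2-dimethyl-5-{[tri(propan-2-yl)silyl]oxy}-2H-chromen-8-yl)prop-2-enal
Product: 18 (3R)-3-(2,2-dimethyl-5-{[tri(propan-2-yl)silyl]oxy}-2H-chromen-8-yl)-5,7-dimethoxy-6-(3-methylbut-2-en-1-yl)-3,4-dihydro-2H-chromen-2-ol (both C2 epimers), via hydroxy aldehyde 17 (not isolated)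
Conditions: 6 (1.5 equiv), 16 (added slowly), (S)-N1,N1-diethyl-3,3-dimethylbutane-1,2-diamine·TfOH (20 mol %), CHCl3, 0 °C; filtration through silica at 0 °C, product carried on without storage
Reagents that add atoms: none
Why: Proposed new method: the primary amine condenses with enal 16 to an α-aryl iminium ion, the ortho carbon of phenol 6 (activated by its hydroxyl, an ortho methoxy and a para methoxy group) adds to the CH2 terminus to form C4–C4a, the enamine so formed is protonated at C3 by the ammonium arm of the catalyst, and hydrolysis releases hydroxy aldehyde 17. The closest known reaction type is the primary-amine-catalysed Friedel–Crafts conjugate addition of indoles to α-substituted acroleins with enantioselective enamine protonation, and iminium-catalysed Friedel–Crafts addition of electron-rich phenols to enals with hemiacetal closure is likewise known; new here is the pairing of a phenol with a 2-arylacrolein. Ring C closes by 6-exo-trig addition of the phenol oxygen to the aldehyde carbonyl (O1–C2), which gives the lactol as both C2 epimers. C3, the only stereocentre carried forward, is set as R by catalyst-controlled delivery of the proton to one face of the enamine. The step needs C- over O-alkylation and one constitution: the two ortho carbons of 6 are equivalent, its para carbon is blocked by the prenyl group, the ring B phenol is silylated, and oxa-Michael adducts can revert under iminium catalysis. Lactol closure withdraws the α-aryl aldehyde from the enamine equilibrium that would otherwise racemise C3.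

Step 11
Reactants: 18 (3R)-3-(2,2-dimethyl-5-{[tri(propan-2-yl)silyl]oxy}-2H-chromen-8-yl)-5,7-dimethoxy-6-(3-methylbut-2-en-1-yl)-3,4-dihydro-2H-chromen-2-ol
Product: 19 ({8-[(3R)-5,7-dimethoxy-6-(3-methylbut-2-en-1-yl)-3,4-dihydro-2H-chromen-3-yl]-2,2-dimethyl-2H-chromen-5-yl}oxy)tri(propan-2-yl)silane
Conditions: Et3SiH (4 equiv), BF3·OEt2 (1.5 equiv), CH2Cl2, −78 → −40 °C; Et3N then aq. NaHCO3
Reagents that add atoms: none
Why: Ionic hydrogenation of the lactol, in which BF3 ionises C2 to the aryloxy-stabilised oxocarbenium ion and excess silane is expected to reduce it faster than it can lose the C3 proton, so ring C and the C3 configuration are kept while the alkenes and the aryl silyl ether are spared at low temperature.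

Step 12
Reactants: 19 ({8-[(3R)-5,7-dimethoxy-6-(3-methylbut-2-en-1-yl)-3,4-dihydro-2H-chromen-3-yl]-2,2-dimethyl-2H-chromen-5-yl}oxy)tri(propan-2-yl)silane
Product: 20 Kanzonol I, 8-[(3R)-5,7-dimethoxy-6-(3-methylbut-2-en-1-yl)-3,4-dihydro-2H-chromen-3-yl]-2,2-dimethyl-2H-chromen-5-ol
Conditions: Bu4NF, AcOH (1:1), THF, 0 °C
Reagents that add atoms: none
Why: Buffered fluoride desilylation of the aryl silyl ether frees the C4′ hydroxyl without acid or strong base, so the prenyl group, the chromene and C3 are untouched.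

**Compound list**

1 | 3,5-dimethoxyphenol | COc1cc(O)cc(OC)c1 | starting material
2 | (3,5-dimethoxyphenoxy)tri(propan-2-yl)silane | COc1cc(O[Si](C(C)C)(C(C)C)C(C)C)cc(OC)c1 | intermediate
3 | prenyl bromide (1-bromo-3-methylbut-2-ene) | CC(C)=CCBr | starting material
4 | (2,6-dimethoxy-4-{[tri(propan-2-yl)silyl]oxy}phenyl)lithium | [Li]c1c(OC)cc(O[Si](C(C)C)(C(C)C)C(C)C)cc1OC | intermediate (not isolated)
5 | [3,5-dimethoxy-4-(3-methylbut-2-en-1-yl)phenoxy]tri(propan-2-yl)silane | COc1cc(O[Si](C(C)C)(C(C)C)C(C)C)cc(OC)c1CC=C(C)C | intermediate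
6 | 3,5-dimethoxy-4-(3-methylbut-2-en-1-yl)phenol | COc1cc(O)cc(OC)c1CC=C(C)C | intermediate
7 | 2,4-dihydroxybenzaldehyde | O=Cc1ccc(O)cc1O | starting material
8 | 2-hydroxy-4-{[tri(propan-2-yl)silyl]oxy}benzaldehyde | O=Cc1ccc(O[Si](C(C)C)(C(C)C)C(C)C)cc1O | intermediate
9 | 2-methylbut-3-yn-2-ol | CC(C)(O)C#C | starting material
10 | 2-methylbut-3-yn-2-yl trifluoroacetate | CC(C)(OC(=O)C(F)(F)F)C#C | intermediate (not isolated)
11 | 2-[(2-methylbut-3-yn-2-yl)oxy]-4-{[tri(propan-2-yl)silyl]oxy}benzaldehyde | O=Cc1ccc(O[Si](C(C)C)(C(C)C)C(C)C)cc1OC(C)(C)C#C | intermediate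
12 | 2-hydroxy-3-(3-methylbuta-1,2-dien-1-yl)-4-{[tri(propan-2-yl)silyl]oxy}benzaldehyde | O=Cc1ccc(O[Si](C(C)C)(C(C)C)C(C)C)c(C=C=C(C)C)c1O | intermediate (not isolated)
13 | 2,2-dimethyl-5-{[tri(propan-2-yl)silyl]oxy}-2H-chromene-8-carbaldehyde | O=Cc1ccc(O[Si](C(C)C)(C(C)C)C(C)C)c2c1OC(C)(C)C=C2 | intermediate
14 | {[8-(2-methoxyethenyl)-2,2-dimethyl-2H-chromen-5-yl]oxy}tri(propan-2-yl)silane (E/Z mixture) | COC=Cc1ccc(O[Si](C(C)C)(C(C)C)C(C)C)c2c1OC(C)(C)C=C2 | intermediate
15 | (2,2-dimethyl-5-{[tri(propan-2-yl)silyl]oxy}-2H-chromen-8-yl)acetaldehyde | O=CCc1ccc(O[Si](C(C)C)(C(C)C)C(C)C)c2c1OC(C)(C)C=C2 | intermediate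
16 | 2-(2,2-dimethyl-5-{[tri(propan-2-yl)silyl]oxy}-2H-chromen-8-yl)prop-2-enal | C=C(C=O)c1ccc(O[Si](C(C)C)(C(C)C)C(C)C)c2c1OC(C)(C)C=C2 | intermediate
17 | (2R)-2-(2,2-dimethyl-5-{[tri(propan-2-yl)silyl]oxy}-2H-chromen-8-yl)-3-[6-hydroxy-2,4-dimethoxy-3-(3-methylbut-2-en-1-yl)phenyl]propanal | O=C[C@H](Cc1c(O)cc(OC)c(CC=C(C)C)c1OC)c1ccc(O[Si](C(C)C)(C(C)C)C(C)C)c2c1OC(C)(C)C=C2 | intermediate (not isolated)
18 | (3R)-3-(2,2-dimethyl-5-{[tri(propan-2-yl)silyl]oxy}-2H-chromen-8-yl)-5,7-dimethoxy-6-(3-methylbut-2-en-1-yl)-3,4-dihydro-2H-chromen-2-ol (both C2 epimers) | COc1cc2c(c(OC)c1CC=C(C)C)C[C@H](c1ccc(O[Si](C(C)C)(C(C)C)C(C)C)c3c1OC(C)(C)C=C3)C(O)O2 | intermediate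
19 | ({8-[(3R)-5,7-dimethoxy-6-(3-methylbut-2-en-1-yl)-3,4-dihydro-2H-chromen-3-yl]-2,2-dimethyl-2H-chromen-5-yl}oxy)tri(propan-2-yl)silane | COc1cc2c(c(OC)c1CC=C(C)C)C[C@H](c1ccc(O[Si](C(C)C)(C(C)C)C(C)C)c3c1OC(C)(C)C=C3)CO2 | intermediate
20 | Kanzonol I, 8-[(3R)-5,7-dimethoxy-6-(3-methylbut-2-en-1-yl)-3,4-dihydro-2H-chromen-3-yl]-2,2-dimethyl-2H-chromen-5-ol | COc1cc2c(c(OC)c1CC=C(C)C)C[C@H](c1ccc(O)c3c1OC(C)(C)C=C3)CO2 | target

**Totals**

Total step count: 12. Longest linear sequence: 9 steps (7 to 20, steps 4–12).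

**Steps most likely to fail**

Step 10. The proton transfer to the α-aryl enamine may show poor facial selectivity, the ring-opened aldehyde may racemise through the amine, and O-alkylation or oligomerisation of the enal may compete. The fallback is known chemistry, an oxazolidinone-auxiliary (Evans) alkylation that forms C3–C4 instead; it sets out from 15 and 6 and comes back at 19. Pinnick oxidation of 15 (NaClO2, NaH2PO4, 2-methylbut-2-ene, tBuOH–H2O) would give (2,2-dimethyl-5-{[tri(propan-2-yl)silyl]oxy}-2H-chromen-8-yl)acetic acid F1. Through its mixed pivalic anhydride F2 (PivCl, Et3N, THF, not isolated), F1 would acylate (4R)-4-benzyl-1,3-oxazolidin-2-one (LiCl) to the N-arylacetyl oxazolidinone F3. Phenol 6 would be ortho-formylated (MgCl2, Et3N, paraformaldehyde, MeCN, reflux) to 6-hydroxy-2,4-dimethoxy-3-(3-methylbut-2-en-1-yl)benzaldehyde F4 and O-allylated (allyl bromide, K2CO3, DMF) to the allyl ether aldehyde F5. Reduction (NaBH4, MeOH) would give the benzyl alcohol F6, and PBr3 (Et2O, 0 °C) the benzyl bromide F7, used at once. The sodium enolate of F3 (NaN(SiMe3)2, THF, −78 °C) would be alkylated by F7 on the face away from the benzyl group to give the alkylated imide F8 with the new centre R. LiBH4 (THF–MeOH, 0 °C) would release the allyl-protected primary alcohol F9 and the auxiliary. Pd(PPh3)4 with morpholine (THF, rt) would remove the allyl group to give the phenol alcohol F10, and Mitsunobu closure of O1–C2 (PPh3, DIAD, THF) would give 19.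

Step 11. The oxocarbenium ion may lose its C3 proton to an enol ether and be reprotonated, eroding the C3 configuration, and the Lewis acid may attack the prenyl or chromene alkene. The fallback avoids acid at the price of opening and re-closing O1–C2; it sets out from 18 and comes back at 19. NaBH4 (THF–MeOH, 0 °C) would reduce the ring-opened form 17 to (2R)-2-(2,2-dimethyl-5-{[tri(propan-2-yl)silyl]oxy}-2H-chromen-8-yl)-3-[6-hydroxy-2,4-dimethoxy-3-(3-methylbut-2-en-1-yl)phenyl]propan-1-ol F11 (the same compound as F10). Intramolecular Mitsunobu etherification (PPh3, DIAD, THF, 0 °C → rt) would then close ring C to 19.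

Step 5. O-alkylation of the hydrogen-bonded, ortho-flanked phenoxide at a tertiary carbon may be slow, and the base may strip the silyl group para to the aldehyde. The fallback forms the C–C bond first and needs no O-alkylation; it sets out from 8 and comes back at 13, bypassing 11. Phenylboronic acid-mediated ortho-condensation of 8 with 3-methylbut-2-enal (PhB(OH)2, EtCO2H, toluene, reflux with removal of water) would give 4-(2-methylprop-1-en-1-yl)-2-phenyl-5-{[tri(propan-2-yl)silyl]oxy}-4H-1,3,2-benzodioxaborinine-8-carbaldehyde F12. On continued heating F12 would fragment to the ortho-quinone methide and electrocyclise to 13.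

**Further compounds**

F1 | step 10 | (2,2-dimethyl-5-{[tri(propan-2-yl)silyl]oxy}-2H-chromen-8-yl)acetic acid | OC(=O)Cc1ccc(O[Si](C(C)C)(C(C)C)C(C)C)c2c1OC(C)(C)C=C2
F2 | step 10 | (2,2-dimethyl-5-{[tri(propan-2-yl)silyl]oxy}-2H-chromen-8-yl)acetic 2,2-dimethylpropanoic anhydride | CC(C)(C)C(=O)OC(=O)Cc1ccc(O[Si](C(C)C)(C(C)C)C(C)C)c2c1OC(C)(C)C=C2
F3 | step 10 | (4R)-4-benzyl-3-[(2,2-dimethyl-5-{[tri(propan-2-yl)silyl]oxy}-2H-chromen-8-yl)acetyl]-1,3-oxazolidin-2-one | O=C(Cc1ccc(O[Si](C(C)C)(C(C)C)C(C)C)c2c1OC(C)(C)C=C2)N1[C@H](Cc2ccccc2)COC1=O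
F4 | step 10 | 6-hydroxy-2,4-dimethoxy-3-(3-methylbut-2-en-1-yl)benzaldehyde | COc1cc(O)c(C=O)c(OC)c1CC=C(C)C
F5 | step 10 | 2,4-dimethoxy-3-(3-methylbut-2-en-1-yl)-6-(prop-2-en-1-yloxy)benzaldehyde | COc1cc(OCC=C)c(C=O)c(OC)c1CC=C(C)C
F6 | step 10 | [2,4-dimethoxy-3-(3-methylbut-2-en-1-yl)-6-(prop-2-en-1-yloxy)phenyl]methanol | COc1cc(OCC=C)c(CO)c(OC)c1CC=C(C)C
F7 | step 10 | 2-(bromomethyl)-3,5-dimethoxy-4-(3-methylbut-2-en-1-yl)-1-(prop-2-en-1-yloxy)benzene | COc1cc(OCC=C)c(CBr)c(OC)c1CC=C(C)C
F8 | step 10 | (4R)-4-benzyl-3-[(2R)-2-(2,2-dimethyl-5-{[tri(propan-2-yl)silyl]oxy}-2H-chromen-8-yl)-3-[2,4-dimethoxy-3-(3-methylbut-2-en-1-yl)-6-(prop-2-en-1-yloxy)phenyl]propanoyl]-1,3-oxazolidin-2-one | O=C([C@H](Cc1c(OCC=C)cc(OC)c(CC=C(C)C)c1OC)c1ccc(O[Si](C(C)C)(C(C)C)C(C)C)c2c1OC(C)(C)C=C2)N1[C@H](Cc2ccccc2)COC1=O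
F9 | step 10 | (2R)-2-(2,2-dimethyl-5-{[tri(propan-2-yl)silyl]oxy}-2H-chromen-8-yl)-3-[2,4-dimethoxy-3-(3-methylbut-2-en-1-yl)-6-(prop-2-en-1-yloxy)phenyl]propan-1-ol | OC[C@H](Cc1c(OCC=C)cc(OC)c(CC=C(C)C)c1OC)c1ccc(O[Si](C(C)C)(C(C)C)C(C)C)c2c1OC(C)(C)C=C2
F10 | step 10 | (2R)-2-(2,2-dimethyl-5-{[tri(propan-2-yl)silyl]oxy}-2H-chromen-8-yl)-3-[6-hydroxy-2,4-dimethoxy-3-(3-methylbut-2-en-1-yl)phenyl]propan-1-ol | OC[C@H](Cc1c(O)cc(OC)c(CC=C(C)C)c1OC)c1ccc(O[Si](C(C)C)(C(C)C)C(C)C)c2c1OC(C)(C)C=C2
F11 | step 11 | (2R)-2-(2,2-dimethyl-5-{[tri(propan-2-yl)silyl]oxy}-2H-chromen-8-yl)-3-[6-hydroxy-2,4-dimethoxy-3-(3-methylbut-2-en-1-yl)phenyl]propan-1-ol | OC[C@H](Cc1c(O)cc(OC)c(CC=C(C)C)c1OC)c1ccc(O[Si](C(C)C)(C(C)C)C(C)C)c2c1OC(C)(C)C=C2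
F12 | step 5 | 4-(2-methylprop-1-en-1-yl)-2-phenyl-5-{[tri(propan-2-yl)silyl]oxy}-4H-1,3,2-benzodioxaborinine-8-carbaldehyde | O=Cc1ccc(O[Si](C(C)C)(C(C)C)C(C)C)c2c1OB(c1ccccc1)OC2C=C(C)C
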